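# Proposed synthesis of [(1S,2R,5R,6S)-5-(benzoyloxy)-1,2,6-trihydroxycyclohexyl]methyl benzoate (13)

Conventions: the ring atoms of the target are numbered C1 (quaternary carbinol), C2 (secondary carbinol next to the methylenes C3 and C4), C5 (benzoyloxy carbon) and C6 (carbinol between C5 and C1); C7 is the CH2O carbon on C1, and O1–O7 are the oxygens on these carbons. TBS = tert-butyldimethylsilyl. Assumption: 1,3-dihydroxyacetone (1) is drawn and counted as the monomer; the commercial solid is its dimer, which reacts as the monomer under the silylation conditions.

## The problem

Target 13 is a single cyclohexane ring whose seven carbons carry five oxygens: a quaternary carbinol C1 with its CH2O carbon C7, a secondary carbinol C2, two methylenes C3 and C4, a benzoyloxy carbon C5 and a carbinol C6. The four stereocentres are contiguous, (1S,2R,5R,6S): O1 is trans to O2 and to O6, O5 is trans to O6, and in the chair with all four ring oxygens equatorial C7 is axial. C1 is the difficult centre, because it is fully substituted, lies between two carbinol carbons and cannot be corrected once it exists. C5 and C6 can be made first in an open chain, where a threo diol is an aldol problem, and can then bias the formation of C1 through a chair; C2 is best kept as a carbonyl to the end, where the hydroxyl on C1 can direct its reduction. The five oxygens must finish in two states, benzoate on O5 and O7 and free hydroxyl on O1, O2 and O6, so each has to be distinguishable at the moment it is acylated. The functionality is fragile toward base: a benzoate beside a free hydroxyl migrates, an acyloxy group on C5 is β to any carbonyl at C1 and can be eliminated, and a tertiary α-ketol can undergo acyloin shift. The feature that opens the synthesis is the C1–C2 bond between two oxygenated carbons: with C2 at the ketone level, C1(OH)–C2(=O) is an α-ketol, the product of an aldehyde–ketone benzoin, and cutting it leaves a C1 ketone flanked by O7 and O6, a dihydroxyacetone unit joined to C5 by an aldol bond.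

## Retrosynthesis

**13 to 12 (O7–acyl bond).** The benzoate on O7 is removed first, which leads to the tetraol monobenzoate 12. O7 is the only primary hydroxyl of 12, so the forward acylation with 6 can rely on kinetic selection. Cutting the O5 benzoate last instead would ask for a choice among three secondary hydroxyls. Carrying an O7 benzoate from the start would place an α-acyloxy ketone in the base-mediated ring closure. The forward step must acylate O7 and leave O2, O6 and O1 alone.

**12 to 11 to 10 (two O–Si bonds, then the C2–H bond).** Both hydroxyls of 12 that were never to be acylated (O6, O7) are traced back to silyl ethers in 11. The hydrogen on C2 is then removed to give ketone 10. C2 is the one stereocentre that has a non-epimerisable, hydroxyl-bearing neighbour able to deliver hydride, so it can safely be set last. Keeping it as a carbonyl is also what turns the C1–C2 bond into a strategic bond. The forward reduction has to place the new hydroxyl trans to O1.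

**10 to 9 (C1–C2 ring bond).** Cutting the α-ketol bond opens the ring to the keto-aldehyde 9. Against the neighbouring ring bonds this cut has three advantages:
- it removes the quaternary centre and the ring in one stroke;
- the nucleophilic carbon (C2) carries no stereocentre;
- both remaining stereocentres (C5, C6) sit in the chain next to the reacting ketone, where they can control its facial selectivity.

Precursor 9 is linear with two stereocentres, whereas 10 is cyclic with three. The forward reaction needs a carbene that adds to the aldehyde and not the ketone. The derived acyl-anion equivalent must attack the ketone face that puts O1 trans to O6. The base must be weak enough to spare the C5 benzoate, which is β to the ketone.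

**9 to 7 to 5 (C2=O from a C=C bond, then the O5–acyl bond).** The aldehyde carbon C2 is traced back to the internal carbon of a terminal alkene in 7, so that no aldehyde is present while the chain is built and acylated. The benzoate is then removed to give the aldol 5, in which O5 is the only free hydroxyl. This is the point at which O5 is told apart from every other oxygen, and it requires no protecting-group step. The forward steps are an ester formation with 6 on a β-hydroxy ketone without elimination, and an ozonolysis.

**5 to 3 and 4 (C5–C6 bond), 3 to 1 and 2.** The threo diol next to the ketone is an aldol retron. Cutting C5–C6 gives the symmetrical ketone 3, in which regiochemistry of enolisation is not an issue, and the aldehyde 4. Both stereocentres arise in this one bond formation, and none has to be bought. A cut at C6–C1 or C4–C5 would instead require a chiral fragment. The forward reaction must be syn-selective and give the (3S,4R) sense of 5 under catalyst control. Ketone 3 is the bis-silyl ether of 1, made with two equivalents of 2.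

## Roads not taken

**Alternative 1:** The cut is double, C2–C3 and C5–C6. It divides the ring into 2,2-dimethyl-1,3-dioxan-5-one A1 (C2, C1, C6 with their oxygens) and acrolein A2 (C3, C4, C5). Forward, a chiral secondary amine would convert A1 into its enamine, and conjugate addition to A2 would form C2–C3. A second enamine on the other α-carbon would then close C5–C6 by aldol addition to give the bridged ketone 6-hydroxy-3,3-dimethyl-2,4-dioxabicyclo[3.3.1]nonan-9-one A3.

Merits:
- The ring comes from two commodity chemicals in one operation.
- The acetal bridge holds O2 and O6 cis, as the target requires.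
- The rigid bicycle offers a defined open face for bringing in C7 at C1. Methylenation followed by dihydroxylation from the carbocyclic side would place O1 trans to O2 and O6.
- O5 is the only free hydroxyl of A3.
- The bridgehead carbons enolise only with difficulty, so a C5 benzoate would be safe from elimination.

In step count, in the differentiation of the oxygens and in the absence of a final site-selective acylation this road is better than the chosen one.

Weak points:
- As a catalytic asymmetric step the annulation has no close analogy. A2 polymerises and forms iminium ions with secondary amines.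
- The first stereocentre formed (C2) is epimerisable, so the absolute configuration is decided only in the aldol closure, which must pass through a conformation with both ring oxygens axial.
- A3 is a β-hydroxy ketone that can reopen by retro-aldol, which would erode diastereomeric and enantiomeric purity.

The chosen plan sets against the shorter sequence that each of its stereocentres is formed by a reaction whose stereochemical course is known for the substrate class.

**Alternative 2:** The cut is C3–C4, the only ring bond between two unfunctionalised carbons. Forward, the tartrate-derived bis(methyl ketone) 4,5-diacetyl-4-[(benzyloxy)methyl]-2,2-dimethyl-1,3-dioxolane A4 (acetyl groups trans) would be deprotonated twice with LiN(iPr)2. The bis-enolate would be oxidised with Cu(OTf)2 (divalent copper), so that the two methyl carbons couple to the trans-fused 1,4-dione A5.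

Merits:
- The configuration at C6 is bought with tartaric acid.
- The quaternary centre C1 is in place before the ring exists, so the ring closure has no stereochemical task.
- The absolute configuration does not depend on a catalyst. In this respect the road is better than the chosen one.

Weak points:
- A4 is itself a multi-step target. It needs alkylation of a tartrate acetonide enolate to the quaternary centre and conversion of two esters into methyl ketones.
- In A4 the proton on C6 is the most acidic, and its removal expels the acetal oxygen on C1, whereas the coupling needs the kinetic bis-enolate on the methyl groups only.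
- The ring must close trans-fused to a dioxolane in competition with intermolecular coupling.
- After the key step C2 and C5 are two ketones in nearly identical surroundings. Both must be reduced with the right sense, and then O5 but not O2 must be benzoylated, for which the structure offers no handle.
- The benzyl ether on O7 must still be exchanged for a benzoate.

The chosen plan distinguishes C2 from C5 from the first carbon–carbon bond on, since C5 is born as the aldol hydroxyl and C2 as an alkene carbon, and it should need about half the number of steps.

**Alternative 3:** Read backward, the cut is C1–C6 with re-formation of C2–C6. Forward, the acylcyclopentanol 3-[(benzoyloxy)acetyl]-2,3-dihydroxycyclopentyl benzoate A6 would, under mild base or BF3·OEt2, shift the oxygen-bearing ring carbon C6 from the carbinol carbon C2 to the acyl carbon C1. This expands the ring to the cyclohexanone [(1R,2S,3R)-3-(benzoyloxy)-1,2-dihydroxy-6-oxocyclohexyl]methyl benzoate A7.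

Merits:
- A7 already carries both benzoates and differs from 13 only in the C2 carbonyl, so one hydroxyl-directed reduction would finish the synthesis. This end-game is shorter and cleaner than the three steps that follow the key step of the chosen plan, and it avoids the site-selective acylation.
- The shift is driven by relief of ring strain.
- The migrating carbon keeps its configuration.

Weak points:
- A6, a cyclopentane with three contiguous stereocentres including a tertiary carbinol that bears an acyl side chain, is no easier to make than the six-membered target. The difficulty is moved, not removed.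
- The step must select migration of C6 over the methylene C3 on the other side of the carbinol, and the electron-poor C6 is the less willing migrating group.
- A7 is itself a tertiary α-ketol and can shift further under the same conditions.
- Under base the free O6 next to the O5 benzoate invites acyl migration.
- The configuration at C1 depends on which face of the acyl carbonyl receives C6, a conformational question without a clear answer.

The chosen plan sets against the better end-game that its key-step precursor 9 should be reached in four steps from commodity chemicals.

Key step: step 5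

## Route

Step 1
Reactants: 1 1,3-dihydroxyacetone; 2 tert-butyldimethylsilyl chloride
Product: 3 1,3-bis[(tert-butyldimethylsilyl)oxy]propan-2-one
Conditions: 2 (2.2 equiv), imidazole (4.5 equiv), DMF, 0 → 23 °C
Reagents that add atoms: tert-butyldimethylsilyl chloride (second equivalent), CC(C)(C)[Si](C)(C)Cl
Why: Standard imidazole-mediated silylation in which each of the two primary hydroxyls takes one silyl group from one equivalent of 2; the dimer of 1 dissociates in the medium and the bis-silyl ether is a stable, symmetrical ketone.

Step 2
Reactants: 3 1,3-bis[(tert-butyldimethylsilyl)oxy]propan-2-one; 4 pent-4-enal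
Product: 5 (3S,4R)-1,3-bis[(tert-butyldimethylsilyl)oxy]-4-hydroxyoct-7-en-2-one
Conditions: O-tert-butyl-D-threonine (20 mol %), 5-methyl-1H-tetrazole (10 mol %), NMP, H2O (3 vol %), 4 → 23 °C; 3 (2 equiv), 4 added slowly
Reagents that add atoms: none
Why: Direct asymmetric syn-aldol by primary-amine enamine catalysis: the amino acid condenses with 3 to a (Z)-enamine held by an N–H···O hydrogen bond to the α-silyloxy oxygen, and its carboxylic acid guides the aldehyde through a chair-like transition state, so that C6 and C5 arise syn. The D-configured catalyst is the one expected to give the D-threo (3S,4R) pattern, the L-catalyst giving the mirror image; slow addition of 4 and excess 3 limit self-condensation of the aldehyde.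

Step 3
Reactants: 5 (3S,4R)-1,3-bis[(tert-butyldimethylsilyl)oxy]-4-hydroxyoct-7-en-2-one; 6 benzoyl chloride
Product: 7 (3S,4R)-1,3-bis[(tert-butyldimethylsilyl)oxy]-2-oxooct-7-en-4-yl benzoate
Conditions: pyridine (3 equiv), 4-(dimethylamino)pyridine (5 mol %), CH2Cl2, 0 °C
Reagents that add atoms: none
Why: Nucleophile-catalysed acylation of the only free hydroxyl; a weak base at low temperature should spare the β-acyloxy ketone from E1cB elimination and avoid silyl migration, and no stereocentre is touched.

Step 4
Reactants: 7 (3S,4R)-1,3-bis[(tert-butyldimethylsilyl)oxy]-2-oxooct-7-en-4-yl benzoate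
Product: 9 (4R,5S)-5,7-bis[(tert-butyldimethylsilyl)oxy]-1,6-dioxoheptan-4-yl benzoate, via ozonide 8 (not isolated)
Conditions: O3, CH2Cl2, −78 °C; then PPh3, −78 → 23 °C
Reagents that add atoms: ozone, [O-][O+]=O
Why: Ozonolysis of the terminal alkene (Criegee mechanism) with reductive work-up of the ozonide; benzoate, silyl ethers and ketone are inert, and the keto-aldehyde is carried on without prolonged storage.

Step 5
Reactants: 9 (4R,5S)-5,7-bis[(tert-butyldimethylsilyl)oxy]-1,6-dioxoheptan-4-yl benzoate
Product: 10 (1R,2S,3R)-2-[(tert-butyldimethylsilyl)oxy]-3-{[(tert-butyldimethylsilyl)oxy]methyl}-3-hydroxy-4-oxocyclohexyl benzoate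
Conditions: cis-2-(pentafluorophenyl)-5a,10b-dihydro-4H,6H-indeno[2,1-b][1,2,4]triazolo[4,3-d][1,4]oxazin-2-ium tetrafluoroborate (10 mol %, enantiomer matched to 9), Et3N (10 mol %), toluene (0.02 M), 23 °C, argon
Reagents that add atoms: none
Why: Et3N deprotonates the acidic N-pentafluorophenyl triazolium salt to the carbene, which adds to the unhindered aldehyde C2 of 9 and not to the α-branched, doubly α-oxygenated ketone; proton transfer gives the enaminol (Breslow intermediate), an acyl-anion equivalent at C2. Its nucleophilic carbon attacks the C1 ketone in a 6-exo-trig closure while the enol proton passes to the ketone oxygen, and collapse of the adduct releases the carbene and the tertiary α-ketol 10. The closest known reaction type is the carbene-catalysed intramolecular crossed aldehyde–ketone benzoin cyclisation of keto-aldehydes to five- and six-membered cyclic α-ketols. C1 is the only new stereocentre and is controlled first by the substrate: in the chair transition state the C5 benzoate and the C6 silyl ether are equatorial, the bulky azolium on C2 is pseudo-equatorial, and the O–H···O=C contact needed for proton transfer then holds the ketone oxygen equatorial and C7 axial, that is O1 trans to O6. The fused indane of the chiral catalyst closes one face of the enaminol and is expected to reinforce this preference, a first screen of both enantiomers of the salt being the direct test of the pairing. The step needs chemoselectivity for the benzoin over enolate chemistry at C6 (E1cB loss of the C5 benzoate, five-membered aldol closure onto the aldehyde); a weak amine base in catalytic amount, a non-polar solvent and the activation of the ketone by its two α-oxygens are meant to secure it. High dilution suppresses intermolecular benzoin, and since the aldehyde has no α-leaving group the internal redox pathway of the enaminol is closed.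

Step 6
Reactants: 10 (1R,2S,3R)-2-[(tert-butyldimethylsilyl)oxy]-3-{[(tert-butyldimethylsilyl)oxy]methyl}-3-hydroxy-4-oxocyclohexyl benzoate
Product: 11 (1R,2S,3S,4R)-2-[(tert-butyldimethylsilyl)oxy]-3-{[(tert-butyldimethylsilyl)oxy]methyl}-3,4-dihydroxycyclohexyl benzoate
Conditions: Me4NBH(OAc)3 (5 equiv), MeCN/AcOH (1:1), −20 → 0 °C
Reagents that add atoms: none
Why: Hydroxyl-directed triacetoxyborohydride reduction (Evans–Saksena type): exchange of an acetate for the tertiary O1 gives an alkoxyborohydride that delivers hydride to C2 from the face of O1, so the new hydroxyl is trans to O1. The intrinsic axial attack on the chair, anti to the axial C7 branch, leads to the same equatorial alcohol.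

Step 7
Reactants: 11 (1R,2S,3S,4R)-2-[(tert-butyldimethylsilyl)oxy]-3-{[(tert-butyldimethylsilyl)oxy]methyl}-3,4-dihydroxycyclohexyl benzoate
Product: 12 (1R,2S,3S,4R)-2,3,4-trihydroxy-3-(hydroxymethyl)cyclohexyl benzoate
Conditions: HF·pyridine, pyridine, THF, 0 → 23 °C
Reagents that add atoms: none
Why: Fluoride-driven cleavage of both silyl ethers in a buffered, weakly acidic medium, chosen over basic fluoride sources so that the O5 benzoate does not migrate to the freed O6.

Step 8
Reactants: 12 (1R,2S,3S,4R)-2,3,4-trihydroxy-3-(hydroxymethyl)cyclohexyl benzoate; 6 benzoyl chloride
Product: 13 [(1S,2R,5R,6S)-5-(benzoyloxy)-1,2,6-trihydroxycyclohexyl]methyl benzoate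
Conditions: pyridine, CH2Cl2, −40 → 0 °C (1.05 equiv of 6)
Reagents that add atoms: none
Why: Kinetically selective acylation of the single primary hydroxyl with one equivalent of acyl chloride at low temperature; the two secondary hydroxyls are flanked by the quaternary centre and the tertiary hydroxyl is unreactive.

## Compound list

1 | 1,3-dihydroxyacetone | OCC(=O)CO | starting material
2 | tert-butyldimethylsilyl chloride | CC(C)(C)[Si](C)(C)Cl | starting material
3 | 1,3-bis[(tert-butyldimethylsilyl)oxy]propan-2-one | CC(C)(C)[Si](C)(C)OCC(=O)CO[Si](C)(C)C(C)(C)C | intermediate
4 | pent-4-enal | C=CCCC=O | starting material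
5 | (3S,4R)-1,3-bis[(tert-butyldimethylsilyl)oxy]-4-hydroxyoct-7-en-2-one | C=CCC[C@@H](O)[C@H](O[Si](C)(C)C(C)(C)C)C(=O)CO[Si](C)(C)C(C)(C)C | intermediate
6 | benzoyl chloride | O=C(Cl)c1ccccc1 | starting material
7 | (3S,4R)-1,3-bis[(tert-butyldimethylsilyl)oxy]-2-oxooct-7-en-4-yl benzoate | C=CCC[C@@H](OC(=O)c1ccccc1)[C@H](O[Si](C)(C)C(C)(C)C)C(=O)CO[Si](C)(C)C(C)(C)C | intermediate
8 | (3S,4R)-1,3-bis[(tert-butyldimethylsilyl)oxy]-2-oxo-6-(1,2,4-trioxolan-3-yl)hexan-4-yl benzoate (ozonide, both epimers at the trioxolane carbon) | C1OOC(CC[C@@H](OC(=O)c2ccccc2)[C@H](O[Si](C)(C)C(C)(C)C)C(=O)CO[Si](C)(C)C(C)(C)C)O1 | intermediate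
9 | (4R,5S)-5,7-bis[(tert-butyldimethylsilyl)oxy]-1,6-dioxoheptan-4-yl benzoate | O=CCC[C@@H](OC(=O)c1ccccc1)[C@H](O[Si](C)(C)C(C)(C)C)C(=O)CO[Si](C)(C)C(C)(C)C | intermediate
10 | (1R,2S,3R)-2-[(tert-butyldimethylsilyl)oxy]-3-{[(tert-butyldimethylsilyl)oxy]methyl}-3-hydroxy-4-oxocyclohexyl benzoate | CC(C)(C)[Si](C)(C)OC[C@]1(O)C(=O)CC[C@@H](OC(=O)c2ccccc2)[C@@H]1O[Si](C)(C)C(C)(C)C | intermediate
11 | (1R,2S,3S,4R)-2-[(tert-butyldimethylsilyl)oxy]-3-{[(tert-butyldimethylsilyl)oxy]methyl}-3,4-dihydroxycyclohexyl benzoate | CC(C)(C)[Si](C)(C)OC[C@]1(O)[C@H](O)CC[C@@H](OC(=O)c2ccccc2)[C@@H]1O[Si](C)(C)C(C)(C)C | intermediate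
12 | (1R,2S,3S,4R)-2,3,4-trihydroxy-3-(hydroxymethyl)cyclohexyl benzoate | OC[C@]1(O)[C@H](O)CC[C@@H](OC(=O)c2ccccc2)[C@@H]1O | intermediate
13 | [(1S,2R,5R,6S)-5-(benzoyloxy)-1,2,6-trihydroxycyclohexyl]methyl benzoate | O=C(OC[C@]1(O)[C@H](O)CC[C@@H](OC(=O)c2ccccc2)[C@@H]1O)c1ccccc1 | target

## Step count and least certain steps

Total step count: 8. Longest linear sequence: 8 steps (from 1 to 13).

**Step 5 (key step).** The process most likely to interfere is enolisation of the C1 ketone toward C6 by the amine base faster than carbene turnover. That would lead to elimination of the C5 benzoate or to an aldol closure onto the aldehyde. Beside this, the facial selectivity at C1 may be insufficient even when catalyst and substrate preferences reinforce each other.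

The fallback sets out from 9 and forms the same C1–C2 bond reductively, without base. Pinacol cyclisation with SmI2 (divalent samarium) in THF/tBuOH at −78 °C should give the cis-1,2-diol, anti to the α-silyloxy group on C6 by the usual chelate model for 1,6-keto-aldehydes. This diol is (1R,2S,3S,4S)-2-[(tert-butyldimethylsilyl)oxy]-3-{[(tert-butyldimethylsilyl)oxy]methyl}-3,4-dihydroxycyclohexyl benzoate F1. Oxidation of its secondary C2 hydroxyl beside the tertiary one (SO3·pyridine, DMSO, iPr2NEt; Parikh–Doering) comes back to the route at 10.

**Step 2.** The process most likely to interfere is self-condensation of the unbranched aldehyde 4 through its own imine and enamine with the primary amine catalyst, giving low conversion to the cross-aldol and possibly eroded syn-selectivity.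

The fallback sets out from 4 and uses a preformed, auxiliary-bound enolate (Evans syn-aldol):
- (S)-4-Benzyloxazolidin-2-one is acylated with [(tert-butyldimethylsilyl)oxy]acetic acid through its pivaloyl mixed anhydride to give (S)-4-benzyl-3-{[(tert-butyldimethylsilyl)oxy]acetyl}oxazolidin-2-one F2.
- Its (Z)-boron enolate (Bu2BOTf, Et3N, CH2Cl2, −78 °C) adds to 4 to give (S)-4-benzyl-3-{(2S,3R)-2-[(tert-butyldimethylsilyl)oxy]-3-hydroxyhept-6-enoyl}oxazolidin-2-one F3.
- Transamination with AlMe3 and N,O-dimethylhydroxylamine hydrochloride gives the Weinreb amide (2S,3R)-2-[(tert-butyldimethylsilyl)oxy]-3-hydroxy-N-methoxy-N-methylhept-6-enamide F4.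
- Addition of excess [(4-methoxybenzyl)oxy]methyllithium, generated from the corresponding tributylstannane with nBuLi, gives (3S,4R)-3-[(tert-butyldimethylsilyl)oxy]-4-hydroxy-1-[(4-methoxybenzyl)oxy]oct-7-en-2-one F5.
- Oxidative removal of the 4-methoxybenzyl group with 2,3-dichloro-5,6-dicyano-1,4-benzoquinone gives (3S,4R)-3-[(tert-butyldimethylsilyl)oxy]-1,4-dihydroxyoct-7-en-2-one F6.
- Silylation of the primary hydroxyl (one equivalent of 2, imidazole, 0 °C) comes back to the route at 5.

**Step 8.** The process most likely to interfere is competing acylation of the secondary hydroxyls O2 and O6, because the primary hydroxyl sits on a quaternary carbon and is less reactive than an ordinary primary alcohol. The result would be mixtures of regioisomeric and over-acylated esters.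

The fallback sets out from 11 and changes the order of events so that O6 stays masked during the acylation:
- Brief treatment with HF·pyridine in pyridine/THF at 0 °C cleaves only the primary silyl ether, giving (1R,2S,3S,4R)-2-[(tert-butyldimethylsilyl)oxy]-3,4-dihydroxy-3-(hydroxymethyl)cyclohexyl benzoate F7.
- Acylation with 6 and pyridine, now with O2 as the only secondary competitor, gives [(1S,2R,5R,6S)-5-(benzoyloxy)-6-[(tert-butyldimethylsilyl)oxy]-1,2-dihydroxycyclohexyl]methyl benzoate F8.
- Removal of the remaining silyl ether with HF·pyridine comes back to the route at 13.

## Further compounds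

F1 | step 5 | (1R,2S,3S,4S)-2-[(tert-butyldimethylsilyl)oxy]-3-{[(tert-butyldimethylsilyl)oxy]methyl}-3,4-dihydroxycyclohexyl benzoate | CC(C)(C)[Si](C)(C)OC[C@]1(O)[C@@H](O)CC[C@@H](OC(=O)c2ccccc2)[C@@H]1O[Si](C)(C)C(C)(C)C
F2 | step 2 | (S)-4-benzyl-3-{[(tert-butyldimethylsilyl)oxy]acetyl}oxazolidin-2-one | CC(C)(C)[Si](C)(C)OCC(=O)N1[C@@H](Cc2ccccc2)COC1=O
F3 | step 2 | (S)-4-benzyl-3-{(2S,3R)-2-[(tert-butyldimethylsilyl)oxy]-3-hydroxyhept-6-enoyl}oxazolidin-2-one | C=CCC[C@@H](O)[C@H](O[Si](C)(C)C(C)(C)C)C(=O)N1[C@@H](Cc2ccccc2)COC1=O
F4 | step 2 | (2S,3R)-2-[(tert-butyldimethylsilyl)oxy]-3-hydroxy-N-methoxy-N-methylhept-6-enamide | C=CCC[C@@H](O)[C@H](O[Si](C)(C)C(C)(C)C)C(=O)N(C)OC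
F5 | step 2 | (3S,4R)-3-[(tert-butyldimethylsilyl)oxy]-4-hydroxy-1-[(4-methoxybenzyl)oxy]oct-7-en-2-one | C=CCC[C@@H](O)[C@H](O[Si](C)(C)C(C)(C)C)C(=O)COCc1ccc(OC)cc1
F6 | step 2 | (3S,4R)-3-[(tert-butyldimethylsilyl)oxy]-1,4-dihydroxyoct-7-en-2-one | C=CCC[C@@H](O)[C@H](O[Si](C)(C)C(C)(C)C)C(=O)CO
F7 | step 8 | (1R,2S,3S,4R)-2-[(tert-butyldimethylsilyl)oxy]-3,4-dihydroxy-3-(hydroxymethyl)cyclohexyl benzoate | OC[C@]1(O)[C@H](O)CC[C@@H](OC(=O)c2ccccc2)[C@@H]1O[Si](C)(C)C(C)(C)C
F8 | step 8 | [(1S,2R,5R,6S)-5-(benzoyloxy)-6-[(tert-butyldimethylsilyl)oxy]-1,2-dihydroxycyclohexyl]methyl benzoate | O=C(OC[C@]1(O)[C@H](O)CC[C@@H](OC(=O)c2ccccc2)[C@@H]1O[Si](C)(C)C(C)(C)C)c1ccccc1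
A1 | alternative 1 | 2,2-dimethyl-1,3-dioxan-5-one | CC1(C)OCC(=O)CO1
A2 | alternative 1 | acrolein (prop-2-enal) | C=CC=O
A3 | alternative 1 | 6-hydroxy-3,3-dimethyl-2,4-dioxabicyclo[3.3.1]nonan-9-one (hydroxyl trans to the adjacent bridgehead oxygen) | O=C1[C@H]2CC[C@@H](O)[C@@H]1OC(C)(C)O2
A4 | alternative 2 | 4,5-diacetyl-4-[(benzyloxy)methyl]-2,2-dimethyl-1,3-dioxolane (acetyl groups trans) | c1ccccc1COC[C@]2(OC(C)(C)O[C@H]2C(C)=O)C(C)=O
A5 | alternative 2 | 3a-[(benzyloxy)methyl]-2,2-dimethyltetrahydro-1,3-benzodioxole-4,7-dione (trans ring fusion) | c1ccccc1COC[C@]2(OC(C)(C)O3)C(=O)CCC(=O)[C@@H]23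
A6 | alternative 3 | (1R,2S)-3-[(benzoyloxy)acetyl]-2,3-dihydroxycyclopentyl benzoate (configuration of the tertiary carbinol carbon left open) | O=C(COC(=O)c1ccccc1)C1(O)CC[C@@H](OC(=O)c2ccccc2)[C@@H]1O
A7 | alternative 3 | [(1R,2S,3R)-3-(benzoyloxy)-1,2-dihydroxy-6-oxocyclohexyl]methyl benzoate | O=C(OC[C@]1(O)C(=O)CC[C@@H](OC(=O)c2ccccc2)[C@@H]1O)c1ccccc1
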